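**Retrosynthetic overview**
1. Acid 20 ⇐ methyl ester 19 ⇐ β-hydroxy ester 17 (E1cB dehydration installs C2=C3; acid-chain numbering C1–C14 throughout).
2. The 1,2-dioxolane is the only ring of the target and is closed late (step 9) from epoxy tertiary allylic alcohol 15 and H2O2: C6–O by reversible SN1 perhydrolysis, C4–O by 5-exo epoxide opening with inversion.
3. 15 ⇐ carbonyl addition (C6–C7) of the alkenylcerium from iodide 7 (C7–C14) to epoxy keto ester 12 (C1–C6 with both ring ethyl groups).
4. 12 ⇐ 1,3-diethylbenzene 8: Birch reduction, enantioselective mono-epoxidation, ozonolytic opening of the temporary six-membered ring.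
5. 7 ⇐ (E)-pent-2-enal 1: asymmetric ethylation, Johnson–Claisen rearrangement (sets C10 and C11=C12), ester-to-alkyne homologation, carboalumination–iodination (sets C7=C8).

Assumption: the target is the (4S,6R,10R) acid as drawn; for the chiral acid of step 9 the matched enantiomer is not assigned in advance and is left for the first run to show.

**Step 1**
Reactants: 1 (2E)-pent-2-enal
Product: 2 (3R,4E)-hept-4-en-3-ol
Conditions: Et2Zn (2.0 equiv), (2R)-3-exo-morpholinoisoborneol [(+)-MIB, 4 mol%], hexane–toluene, 0 °C; then aq. NH4Cl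
Reagents that add atoms: diethylzinc, CC[Zn]CC
Why: Amino-alcohol-catalysed enantioselective dialkylzinc addition to an aldehyde (Noyori–Nugent type), in which the chiral ethylzinc alkoxide chelate delivers ethyl to the Re face of the enal and sets the (R)-carbinol that is later relayed to C10.

**Step 2**
Reactants: 2 (3R,4E)-hept-4-en-3-ol
Product: 3 ethyl (3R,4E)-3-ethylhept-4-enoate
Conditions: MeC(OEt)3 (5 equiv), EtCO2H (cat.), 140 °C, EtOH distilled off
Reagents that add atoms: triethyl orthoacetate, CC(OCC)(OCC)OCC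
Why: Johnson–Claisen [3,3]-sigmatropic rearrangement through a chair transition state with the carbinol ethyl group equatorial gives the new (E)-alkene (future C11=C12) and transfers the C–O chirality suprafacially to the new C–C bond, setting the future C10 centre as (R).

**Step 3**
Reactants: 3 ethyl (3R,4E)-3-ethylhept-4-enoate
Product: 5 (4R,5E)-4-ethyloct-5-en-1-yne, via aldehyde (3R,4E)-3-ethylhept-4-enal 4 (not isolated)
Conditions: i-Bu2AlH (1.1 equiv), CH2Cl2, −78 °C; then MeOH, K2CO3, dimethyl (1-diazo-2-oxopropyl)phosphonate, −78 °C → rt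
Reagents that add atoms: dimethyl (1-diazo-2-oxopropyl)phosphonate, CC(=O)C(=[N+]=[N-])P(=O)(OC)OC
Why: Half-reduction of the ester to the aldehyde followed in the same flask by Ohira–Bestmann (Seyferth–Gilbert) homologation gives the terminal alkyne, and the β-stereocentre is not enolisable and so is untouched.

**Step 4**
Reactants: 5 (4R,5E)-4-ethyloct-5-en-1-yne
Product: 7 (1E,4R,5E)-4-ethyl-1-iodo-2-methylocta-1,5-diene, via alkenyl(dimethyl)alane 6 (not isolated)
Conditions: Me3Al (2.5 equiv), Cp2ZrCl2 (0.25 equiv), CH2Cl2, 0 °C → rt; then I2, THF, −30 °C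
Reagents that add atoms: trimethylaluminium, C[Al](C)C; iodine, II
Why: Negishi zirconium-catalysed carboalumination adds methyl and aluminium syn across the terminal alkyne with methyl on the internal carbon, and iodinolysis with retention gives the (E)-trisubstituted alkenyl iodide, fixing the C7=C8 geometry.

**Step 5**
Reactants: 8 1,3-diethylbenzene
Product: 9 1,5-diethylcyclohexa-1,4-diene
Conditions: Li, NH3 (l), THF, t-BuOH, −78 → −33 °C; then NH4Cl
Reagents that add atoms: none
Why: Birch reduction leaves both alkyl groups on the residual double bonds, giving the skipped diene whose six ring carbons are C1–C6 of the acid chain with both ethyl groups in place.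

**Step 6**
Reactants: 9 1,5-diethylcyclohexa-1,4-diene
Product: 10 (1R,6S)-1,3-diethyl-7-oxabicyclo[4.1.0]hept-3-ene
Conditions: 1,2:4,5-di-O-isopropylidene-β-L-erythro-2,3-hexodiulo-2,6-pyranose (L-fructose-derived Shi ketone, 30 mol%), 2KHSO5·KHSO4·K2SO4 (0.7 equiv KHSO5), K2CO3, Bu4NHSO4, MeCN–CH2(OMe)2–aq. Na2B4O7, 0 °C
Reagents that add atoms: potassium peroxymonosulfate (KHSO5), [K+].[O-]S(=O)(=O)OO
Why: Shi asymmetric epoxidation by the chiral dioxirane through the spiro transition state; the two alkenes are homotopic, so the catalyst's face preference gives the same (1R,6S)-oxirane at either one (the D-fructose ketone would give the antipode by analogy with its (R,R)-selectivity for 1-substituted cyclohexenes), and limiting oxidant keeps bis-epoxide low while unreacted 9 is recycled.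

**Step 7**
Reactants: 10 (1R,6S)-1,3-diethyl-7-oxabicyclo[4.1.0]hept-3-ene
Product: 12 methyl 2-[(2S,3R)-3-ethyl-3-(2-oxobutyl)oxiran-2-yl]acetate, via methoxy hydroperoxide 11 (not isolated)
Conditions: O3, NaHCO3, CH2Cl2–MeOH (5:1), −78 °C; then Ac2O, pyridine, CH2Cl2, 0 °C → rt
Reagents that add atoms: ozone, [O-][O+]=O; methanol, CO
Why: Schreiber unsymmetrical ozonolysis, in which the primary ozonide of the trisubstituted alkene fragments to the ethyl ketone and an aldehyde oxide that methanol traps as the α-methoxy hydroperoxide, whose acetylation–elimination gives the methyl ester without touching the oxirane stereocentres.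

**Step 8**
Reactants: 7 (1E,4R,5E)-4-ethyl-1-iodo-2-methylocta-1,5-diene; 12 methyl 2-[(2S,3R)-3-ethyl-3-(2-oxobutyl)oxiran-2-yl]acetate
Product: 15 methyl 2-[(2S,3R)-3-[(3E,6R,7E)-2,6-diethyl-2-hydroxy-4-methyldeca-3,7-dien-1-yl]-3-ethyloxiran-2-yl]acetate (both epimers at the carbinol carbon), via alkenyllithium 13 (not isolated), via alkenylcerium dichloride 14 (not isolated)
Conditions: 7, t-BuLi (2.0 equiv), Et2O, −78 °C; CeCl3 (anhydrous), THF, −78 °C; then 12, −78 °C; pH 7 phosphate buffer
Reagents that add atoms: none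
Why: Iodine–lithium exchange with retention of alkene geometry and transmetalation to the weakly basic organocerium (Imamoto conditions) allow 1,2-addition to the enolisable ketone in the presence of the ester and the epoxide; the new carbinol centre forms unselectively, which is irrelevant because it is ionised in step 9.

**Step 9**
Reactants: 15 methyl 2-[(2S,3R)-3-[(3E,6R,7E)-2,6-diethyl-2-hydroxy-4-methyldeca-3,7-dien-1-yl]-3-ethyloxiran-2-yl]acetate
Product: 17 methyl (3S)-3-[(3S,5R)-3,5-diethyl-5-[(1E,4R,5E)-4-ethyl-2-methylocta-1,5-dien-1-yl]-1,2-dioxolan-3-yl]-3-hydroxypropanoate, via allylic hydroperoxide 16 (not isolated)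
Conditions: H2O2 (anhydrous, 2.5 equiv in Et2O), the matched enantiomer of 3,3′-bis(2,4,6-triisopropylphenyl)-1,1′-binaphthyl-2,2′-diyl N-triflylphosphoramide (5 mol%), toluene, −30 → 0 °C; then aq. NaHCO3
Reagents that add atoms: hydrogen peroxide, OO
Why: Proposed new method: a Brønsted-acid-catalysed perhydrolysis/epoxide-opening cascade with dynamic kinetic resolution, in which the acid ionises the tertiary allylic alcohol (either epimer) to a doubly tertiary allyl cation that H2O2 captures reversibly to give the two C6-epimeric hydroperoxides 16 (the C8 regioisomer cannot cyclise and returns through the same cation), and the hydroperoxide then opens the acid-activated epoxide 5-exo at its tertiary carbon with inversion, so that both peroxide C–O bonds are formed, C4 is set as (S) stereospecifically and C6 is set as (R) under Curtin–Hammett control because the broad 2-methylalkenyl arm sits syn to the tied-back epoxide carbon C3 (both ethyl groups cis), a preference the chiral phosphoramide anion, hydrogen-bonded to the OOH donor and the epoxide oxygen, is chosen to reinforce; the closest known reactions are the acid-catalysed perhydrolysis of tertiary allylic alcohols and of trisubstituted epoxides (inversion at the tertiary carbon) and chiral-phosphoric-acid-catalysed intramolecular epoxide openings.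

**Step 10**
Reactants: 17 methyl (3S)-3-[(3S,5R)-3,5-diethyl-5-[(1E,4R,5E)-4-ethyl-2-methylocta-1,5-dien-1-yl]-1,2-dioxolan-3-yl]-3-hydroxypropanoate
Product: 19 methyl (2E)-3-[(3S,5R)-3,5-diethyl-5-[(1E,4R,5E)-4-ethyl-2-methylocta-1,5-dien-1-yl]-1,2-dioxolan-3-yl]prop-2-enoate, via mesylate 18 (not isolated)
Conditions: MsCl, Et3N, CH2Cl2, 0 °C; then DBU, rt
Reagents that add atoms: none
Why: Sulfonylation of the β-hydroxy ester and E1cB elimination give the conjugated (E)-enoate, and because neither peroxide carbon carries hydrogen, base-induced Kornblum–DeLaMare cleavage is impossible and C4 and C6 are untouched.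

**Step 11**
Reactants: 19 methyl (2E)-3-[(3S,5R)-3,5-diethyl-5-[(1E,4R,5E)-4-ethyl-2-methylocta-1,5-dien-1-yl]-1,2-dioxolan-3-yl]prop-2-enoate
Product: 20 (2E)-3-[(3S,5R)-3,5-diethyl-5-[(1E,4R,5E)-4-ethyl-2-methylocta-1,5-dien-1-yl]-1,2-dioxolan-3-yl]prop-2-enoic acid
Conditions: LiOH, THF–H2O (3:1), 0 °C → rt; then 1 M HCl to pH 3
Reagents that add atoms: lithium hydroxide, [Li+].[OH-]
Why: Saponification (acyl-oxygen ester hydrolysis) of the methyl ester, to which the fully substituted dialkyl peroxide, the three alkenes and the three stereocentres are inert.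

**Compound list**
1 | (2E)-pent-2-enal | CC/C=C/C=O | starting material
2 | (3R,4E)-hept-4-en-3-ol | CC[C@@H](O)/C=C/CC | intermediate
3 | ethyl (3R,4E)-3-ethylhept-4-enoate | CC/C=C/[C@H](CC)CC(=O)OCC | intermediate
4 | (3R,4E)-3-ethylhept-4-enal (not isolated) | CC/C=C/[C@H](CC)CC=O | intermediate
5 | (4R,5E)-4-ethyloct-5-en-1-yne | CC/C=C/[C@H](CC)CC#C | intermediate
6 | [(1E,4R,5E)-4-ethyl-2-methylocta-1,5-dien-1-yl]dimethylalane (not isolated) | CC/C=C/[C@H](CC)C/C(C)=C/[Al](C)C | intermediate
7 | (1E,4R,5E)-4-ethyl-1-iodo-2-methylocta-1,5-diene | CC/C=C/[C@H](CC)C/C(C)=C/I | intermediate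
8 | 1,3-diethylbenzene | CCc1cccc(CC)c1 | starting material
9 | 1,5-diethylcyclohexa-1,4-diene | CCC1=CCC=C(CC)C1 | intermediate
10 | (1R,6S)-1,3-diethyl-7-oxabicyclo[4.1.0]hept-3-ene | CCC1=CC[C@@H]2O[C@]2(CC)C1 | intermediate
11 | 1-[(2R,3S)-2-ethyl-3-(2-hydroperoxy-2-methoxyethyl)oxiran-2-yl]butan-2-one (not isolated) | CCC(=O)C[C@@]1(CC)O[C@H]1CC(OC)OO | intermediate
12 | methyl 2-[(2S,3R)-3-ethyl-3-(2-oxobutyl)oxiran-2-yl]acetate | CCC(=O)C[C@@]1(CC)O[C@H]1CC(=O)OC | intermediate
13 | [(1E,4R,5E)-4-ethyl-2-methylocta-1,5-dien-1-yl]lithium (not isolated) | CC/C=C/[C@H](CC)C/C(C)=C/[Li] | intermediate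
14 | dichloro[(1E,4R,5E)-4-ethyl-2-methylocta-1,5-dien-1-yl]cerium (not isolated) | CC/C=C/[C@H](CC)C/C(C)=C/[Ce](Cl)Cl | intermediate
15 | methyl 2-[(2S,3R)-3-[(3E,6R,7E)-2,6-diethyl-2-hydroxy-4-methyldeca-3,7-dien-1-yl]-3-ethyloxiran-2-yl]acetate (both carbinol epimers) | CC/C=C/[C@H](CC)C/C(C)=C/C(O)(CC)C[C@@]1(CC)O[C@H]1CC(=O)OC | intermediate
16 | methyl 2-[(2S,3R)-3-[(3E,6R,7E)-2,6-diethyl-2-hydroperoxy-4-methyldeca-3,7-dien-1-yl]-3-ethyloxiran-2-yl]acetate (both epimers, not isolated) | CC/C=C/[C@H](CC)C/C(C)=C/C(OO)(CC)C[C@@]1(CC)O[C@H]1CC(=O)OC | intermediate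
17 | methyl (3S)-3-[(3S,5R)-3,5-diethyl-5-[(1E,4R,5E)-4-ethyl-2-methylocta-1,5-dien-1-yl]-1,2-dioxolan-3-yl]-3-hydroxypropanoate | CC/C=C/[C@H](CC)C/C(C)=C/[C@@]1(CC)C[C@]([C@@H](O)CC(=O)OC)(CC)OO1 | intermediate
18 | methyl (3S)-3-[(3S,5R)-3,5-diethyl-5-[(1E,4R,5E)-4-ethyl-2-methylocta-1,5-dien-1-yl]-1,2-dioxolan-3-yl]-3-(methanesulfonyloxy)propanoate (not isolated) | CC/C=C/[C@H](CC)C/C(C)=C/[C@@]1(CC)C[C@]([C@@H](OS(C)(=O)=O)CC(=O)OC)(CC)OO1 | intermediate
19 | methyl (2E)-3-[(3S,5R)-3,5-diethyl-5-[(1E,4R,5E)-4-ethyl-2-methylocta-1,5-dien-1-yl]-1,2-dioxolan-3-yl]prop-2-enoate | CC/C=C/[C@H](CC)C/C(C)=C/[C@@]1(CC)C[C@](/C=C/C(=O)OC)(CC)OO1 | intermediate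
20 | (2E)-3-[(3S,5R)-3,5-diethyl-5-[(1E,4R,5E)-4-ethyl-2-methylocta-1,5-dien-1-yl]-1,2-dioxolan-3-yl]prop-2-enoic acid | CC/C=C/[C@H](CC)C/C(C)=C/[C@@]1(CC)C[C@](/C=C/C(=O)O)(CC)OO1 | target

**Step count and risks**
Total step count: 11. Longest linear sequence: 8 steps (1, 2, 3, 4, 8, 9, 10, 11).

The three steps most likely to fail are given in route order; step 9 is the least certain.

Step 6 can fail through bis-epoxidation of the symmetric diene or an ee below about 90% for a non-conjugated alkylcyclohexene. The fallback sets out from 9 and comes back at 12, and it exchanges the order of ring cleavage and epoxidation. One alkene of 9 is ozonised (O3, 0.9 equiv, CH2Cl2–MeOH, NaHCO3; Ac2O, pyridine) to the acyclic keto ester methyl (3Z)-4-ethyl-6-oxooct-3-enoate F1. Its only alkene is then epoxidised with the same L-fructose-derived ketone and KHSO5 to give 12, so over-oxidation cannot occur at that stage.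

Step 7 can fail through the wrong sense of primary-ozonide cleavage, attack of the peroxidic intermediate on the neighbouring epoxide, or loss of the base-sensitive β,γ-epoxy ketone. The fallback sets out from 10 and comes back at 12 by a peroxide-free stepwise cleavage. OsO4 (cat.) with N-methylmorpholine N-oxide dihydroxylates the remaining alkene to (1R,6S)-1,3-diethyl-7-oxabicyclo[4.1.0]heptane-3,4-diol F2. NaIO4 cleaves the diol to 2-[(2S,3R)-3-ethyl-3-(2-oxobutyl)oxiran-2-yl]acetaldehyde F3. Buffered NaClO2 (NaH2PO4, 2-methylbut-2-ene) oxidises it to 2-[(2S,3R)-3-ethyl-3-(2-oxobutyl)oxiran-2-yl]acetic acid F4, and TMSCHN2 in MeOH–toluene esterifies F4 to 12.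

Step 9 is the proposed cascade. It can fail through:
- low cis/trans selectivity at C6 if the epimeric hydroperoxides do not equilibrate or the transition states are not differentiated;
- capture of the allyl cation by the C3 hydroxyl (a tetrahydrofuran) if the epoxide is perhydrolysed intermolecularly first;
- lactonisation of the epoxide by the ester carbonyl;
- Hock-type cleavage of the allylic hydroperoxide;
- epimerisation of 17 by re-ionisation at C6.

The fallback uses known reactions only, sets out from 9 and comes back at 19. It gives up the epoxide logic: the ring is closed by the known palladium-catalysed cyclisation of an unsaturated tertiary hydroperoxide and the side chain is attached afterwards by cross-coupling.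
- 9 is ozonised to keto ester F1 as in the fallback to step 6.
- Prop-1-ynylmagnesium bromide with CeCl3 adds to the ketone to give racemic methyl (3Z)-4,6-diethyl-6-hydroxynon-3-en-7-ynoate F5.
- H2O2 (50%) with catalytic H2SO4 converts the tertiary propargylic alcohol into methyl (3Z)-4,6-diethyl-6-hydroperoxynon-3-en-7-ynoate F6.
- Pd(OAc)2 (10 mol%) with p-benzoquinone in 1,4-dioxane closes the dioxolane by peroxypalladation and β-hydride elimination towards the ester. After chromatographic removal of the trans isomer and preparative chiral-phase HPLC this gives methyl (2E)-3-[(3S,5R)-3,5-diethyl-5-(prop-1-yn-1-yl)-1,2-dioxolan-3-yl]prop-2-enoate F7.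
- Cp2Zr(H)Cl then I2 gives methyl (2E)-3-[(3S,5R)-3,5-diethyl-5-[(1E)-2-iodoprop-1-en-1-yl]-1,2-dioxolan-3-yl]prop-2-enoate F8.
- For the coupling partner, ester 3 is saponified (LiOH) to (3R,4E)-3-ethylhept-4-enoic acid F9, iododecarboxylated (PhI(OAc)2, I2, hν) to (3S,4E)-3-(iodomethyl)hept-4-ene F10 and converted (t-BuLi, then ZnCl2) into [(2S,3E)-2-ethylhex-3-en-1-yl]zinc chloride F11.
- Negishi coupling of F8 with F11 (Pd(PPh3)4, THF) gives 19.

**Further compounds**
F1 | step 6 | methyl (3Z)-4-ethyl-6-oxooct-3-enoate | CCC(=O)C/C(CC)=C\CC(=O)OC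
F2 | step 7 | (1R,6S)-1,3-diethyl-7-oxabicyclo[4.1.0]heptane-3,4-diol (diol carbons as formed) | CCC1(O)C(O)C[C@@H]2O[C@]2(CC)C1
F3 | step 7 | 2-[(2S,3R)-3-ethyl-3-(2-oxobutyl)oxiran-2-yl]acetaldehyde | CCC(=O)C[C@@]1(CC)O[C@H]1CC=O
F4 | step 7 | 2-[(2S,3R)-3-ethyl-3-(2-oxobutyl)oxiran-2-yl]acetic acid | CCC(=O)C[C@@]1(CC)O[C@H]1CC(=O)O
F5 | step 9 | methyl (3Z)-4,6-diethyl-6-hydroxynon-3-en-7-ynoate (racemic) | CC#CC(O)(CC)C/C(CC)=C\CC(=O)OC
F6 | step 9 | methyl (3Z)-4,6-diethyl-6-hydroperoxynon-3-en-7-ynoate (racemic) | CC#CC(OO)(CC)C/C(CC)=C\CC(=O)OC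
F7 | step 9 | methyl (2E)-3-[(3S,5R)-3,5-diethyl-5-(prop-1-yn-1-yl)-1,2-dioxolan-3-yl]prop-2-enoate | CC#C[C@@]1(CC)C[C@](/C=C/C(=O)OC)(CC)OO1
F8 | step 9 | methyl (2E)-3-[(3S,5R)-3,5-diethyl-5-[(1E)-2-iodoprop-1-en-1-yl]-1,2-dioxolan-3-yl]prop-2-enoate | I/C(C)=C/[C@@]1(CC)C[C@](/C=C/C(=O)OC)(CC)OO1
F9 | step 9 | (3R,4E)-3-ethylhept-4-enoic acid | CC/C=C/[C@H](CC)CC(=O)O
F10 | step 9 | (3S,4E)-3-(iodomethyl)hept-4-ene | CC/C=C/[C@H](CC)CI
F11 | step 9 | [(2S,3E)-2-ethylhex-3-en-1-yl]zinc chloride | CC/C=C/[C@H](CC)C[Zn]Cl
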